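**Plan**

1. Numbering (germacrane convention): ring carbons C1–C10, with CO2Me (C14) on C10 and CH3 on C4; O6/C6 and C7 carry the lactone (C11, C12 carbonyl, C13 methylene); C8 carries the methacrylate.
2. Cuts: the C8 ester, the C11=C13 methylene, the lactone bond O6–C12, then the ring bond C5–C6 (alkenyl iodide plus aldehyde); the open chain is cut at C1=C10 (olefination), C9–C10 (phosphonate alkylation) and C7–C11 (enolate allylation).
3. Enabling feature: C6, the carbinol carbon of the five-membered lactone, is allylic to the E-configured C4=C5 alkene of the ten-membered ring, so C5–C6 is the bond that an alkenylmetal addition to a C6 aldehyde makes.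
4. Forward order: a C6–C9 unit carrying C7, C8 and the C11–C12 arm is extended to the C10 phosphonate and joined to a C1–C5 iodoenal; the ten-membered carbocycle closes first, the γ-lactone second, and C13 and the methacrylate come last.
5. Stereochemistry: C8 from (S)-benzyl glycidyl ether; C7 by anti-selective Fráter–Seebach allylation under control of C8; C6 in the ring closure under control of C7; C4=C5 (E) from syn-carbometalation; C1=C10 from an E-selective Horner–Wadsworth–Emmons reaction.

Key step: step 13

Remark: the ring-closure product is assumed to survive work-up as the open hydroxy ester; any lactone formed in the same flask would be combined with the product of the following step.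

**Route**

Step 1
Reactants: 1 (S)-benzyl glycidyl ether [(2S)-2-[(benzyloxy)methyl]oxirane]
Product: 2 methyl (3S)-4-(benzyloxy)-3-hydroxybutanoate
Conditions: CO (40 bar), MeOH, Co2(CO)8 (5 mol%), 3-hydroxypyridine (10 mol%), THF, 60 °C
Reagents that add atoms: carbon monoxide [C-]#[O+]; methanol CO
Why: Cobalt-catalysed methoxycarbonylation of a terminal epoxide, in which the tetracarbonylcobaltate opens the ring at the unsubstituted carbon, CO inserts and methanol releases the β-hydroxy ester, so the C8 stereocentre of 1 is carried over untouched.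

Step 2
Reactants: 2 methyl (3S)-4-(benzyloxy)-3-hydroxybutanoate; 3 allyl bromide
Product: 5 methyl (2R)-2-[(1S)-2-(benzyloxy)-1-hydroxyethyl]pent-4-enoate, via dilithium alkoxide enolate 4 (not isolated)
Conditions: LiN(iPr)2 (2.2 equiv), THF, −78 → −20 °C; then 3, DMPU, −78 → −10 °C
Reagents that add atoms: none
Why: Fráter–Seebach alkylation, in which the six-membered lithium chelate of the alkoxide enolate is allylated on the face away from its CH2OBn substituent, which should set C7 anti to the C8 hydroxyl.

Step 3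
Reactants: 5 methyl (2R)-2-[(1S)-2-(benzyloxy)-1-hydroxyethyl]pent-4-enoate
Product: 6 (2S,3S)-4-(benzyloxy)-2-(prop-2-en-1-yl)butane-1,3-diol
Conditions: LiAlH4, THF, 0 °C
Reagents that add atoms: none
Why: Hydride reduction of the methyl ester to the primary C6 alcohol, which leaves both stereocentres, the alkene and the benzyl ether untouched.

Step 4
Reactants: 6 (2S,3S)-4-(benzyloxy)-2-(prop-2-en-1-yl)butane-1,3-diol
Product: 7 (2S,3S)-2-allyl-4-(benzyloxy)-1,3-bis[(tert-butyldimethylsilyl)oxy]butane
Conditions: TBSOTf (2.5 equiv), 2,6-lutidine, CH2Cl2, −78 → 0 °C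
Reagents that add atoms: tert-butyldimethylsilyl triflate CC(C)(C)[Si](C)(C)OS(=O)(=O)C(F)(F)F
Why: Exhaustive silylation with a silyl triflate protects the primary C6 and the hindered secondary C8 hydroxyls in one operation, and the two silyl ethers differ enough in hindrance to be told apart in step 11.

Step 5
Reactants: 7 (2S,3S)-2-allyl-4-(benzyloxy)-1,3-bis[(tert-butyldimethylsilyl)oxy]butane
Product: 8 methyl (3S,4S)-5-(benzyloxy)-4-[(tert-butyldimethylsilyl)oxy]-3-{[(tert-butyldimethylsilyl)oxy]methyl}pentanoate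
Conditions: O3, NaOH (2.5 M in MeOH), CH2Cl2, −78 °C, stopped at the first excess of ozone
Reagents that add atoms: ozone [O-][O+]=O; methanol CO
Why: Ozonolysis in methanolic NaOH turns the terminal alkene directly into the C12 methyl ester through oxidation of the methyl hemiacetal of the aldehyde, with loss of the terminal carbon, under conditions the silyl ethers should tolerate at −78 °C.

Step 6
Reactants: 8 methyl (3S,4S)-5-(benzyloxy)-4-[(tert-butyldimethylsilyl)oxy]-3-{[(tert-butyldimethylsilyl)oxy]methyl}pentanoate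
Product: 9 methyl (3S,4S)-4-[(tert-butyldimethylsilyl)oxy]-3-{[(tert-butyldimethylsilyl)oxy]methyl}-5-hydroxypentanoate
Conditions: H2 (1 atm), Pd(OH)2/C, EtOAc, rt
Reagents that add atoms: none
Why: Hydrogenolysis of the benzyl ether, possible now that no alkene is present, frees the C9 hydroxyl under neutral conditions that should leave the silyl ethers and the ester alone.

Step 7
Reactants: 9 methyl (3S,4S)-4-[(tert-butyldimethylsilyl)oxy]-3-{[(tert-butyldimethylsilyl)oxy]methyl}-5-hydroxypentanoate; 10 trimethyl phosphonoacetate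
Product: 12 dimethyl (4R,5S)-4-[(tert-butyldimethylsilyl)oxy]-5-{[(tert-butyldimethylsilyl)oxy]methyl}-2-(dimethoxyphosphoryl)heptanedioate (both C10 epimers), via triflate 11 (not isolated)
Conditions: Tf2O, 2,6-lutidine, CH2Cl2, −78 °C; then added cold to 10/NaH (3 equiv), THF–DMF, −40 → 0 °C
Reagents that add atoms: none
Why: SN2 alkylation of a phosphonate-stabilised carbanion, in which the primary triflate, the most reactive leaving group for this β-branched β-silyloxy carbon, is displaced at low temperature to form C9–C10; the new C10 centre is of no consequence because it becomes sp2 in step 10.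

Step 8
Reactants: 13 4-pentyn-1-ol
Product: 15 (4E)-5-iodo-4-methylpent-4-en-1-ol, via alkenylalane 14 (not isolated)
Conditions: AlMe3 (3 equiv), Cp2ZrCl2 (0.25 equiv), CH2Cl2, 0 °C → rt; then I2, THF, −30 → 0 °C
Reagents that add atoms: trimethylaluminium C[Al](C)C; iodine II
Why: Negishi zirconium-catalysed carboalumination adds methyl and aluminium syn across the alkyne with the metal at the terminus, and iodinolysis with retention should give the E alkenyl iodide (C4=C5).

Step 9
Reactants: 15 (4E)-5-iodo-4-methylpent-4-en-1-ol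
Product: 16 (4E)-5-iodo-4-methylpent-4-enal
Conditions: Dess–Martin periodinane, CH2Cl2, 0 °C → rt
Reagents that add atoms: none
Why: Dess–Martin oxidation of the primary alcohol to the C1 aldehyde, which does not touch the alkenyl iodide.

Step 10
Reactants: 12 the C10 phosphonate; 16 (4E)-5-iodo-4-methylpent-4-enal
Product: 17 dimethyl (2E,4R,5S)-4-[(tert-butyldimethylsilyl)oxy]-5-{[(tert-butyldimethylsilyl)oxy]methyl}-2-[(4E)-5-iodo-4-methylpent-4-en-1-ylidene]heptanedioate
Conditions: LiCl, DBU, MeCN, 0 °C → rt
Reagents that add atoms: none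
Why: Horner–Wadsworth–Emmons olefination under Masamune–Roush conditions forms C1=C10, and reversible addition of the α-branched phosphonate anion should favour the enoate with C2 trans to CO2Me, which is the E alkene with ring carbons C2 and C9 cis that the target needs.

Step 11
Reactants: 17 the bis-silyl enoate
Product: 18 dimethyl (2E,4R,5S)-4-[(tert-butyldimethylsilyl)oxy]-5-(hydroxymethyl)-2-[(4E)-5-iodo-4-methylpent-4-en-1-ylidene]heptanedioate
Conditions: HF·pyridine, pyridine, THF, 0 °C
Reagents that add atoms: none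
Why: Chemoselective desilylation, in which buffered HF·pyridine cleaves the unhindered primary silyl ether at C6 much faster than the secondary one at C8, and the near-neutral medium should keep the γ-hydroxy ester from lactonising before it is oxidised.

Step 12
Reactants: 18 the C6 alcohol
Product: 19 dimethyl (2E,4R,5R)-4-[(tert-butyldimethylsilyl)oxy]-5-formyl-2-[(4E)-5-iodo-4-methylpent-4-en-1-ylidene]heptanedioate (C5 alkenyl iodide, C6 aldehyde)
Conditions: Dess–Martin periodinane, pyridine, CH2Cl2, 0 °C; crude product used at once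
Reagents that add atoms: none
Why: Dess–Martin oxidation under buffered, non-basic conditions should give the C6 aldehyde without epimerising C7 or eliminating the C8 silyloxy group.

Step 13
Reactants: 19 the iodo aldehyde
Product: 20 methyl (1E,5E,7R,8S,9R)-9-[(tert-butyldimethylsilyl)oxy]-7-hydroxy-8-(2-methoxy-2-oxoethyl)-5-methylcyclodeca-1,5-diene-1-carboxylate (ten-membered ring, C6 allylic alcohol)
Conditions: CrCl2 (15 equiv), NiCl2 (0.15 equiv), degassed DMSO, rt, slow addition of 19 to 2 mM
Reagents that add atoms: none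
Why: Reduction of NiCl2 by CrCl2 gives zerovalent nickel, which adds oxidatively to the C5–I bond without loss of the E geometry; transmetalation to trivalent chromium then gives an alkenylchromium species that attacks the C6 aldehyde. The closest known reaction type is the intramolecular Nozaki–Hiyama–Kishi coupling of an alkenyl iodide with an aldehyde, used to close medium and large carbocycles as allylic alcohols. The ten-membered ring closes by 10-exo-trig addition to the carbonyl, and high dilution is meant to let ring closure outrun intermolecular coupling. The new C6 stereocentre is controlled by C7: with the forming C5–C6 bond gauche to C7–C8 as the ring demands, the carbonyl oxygen should lie next to H7 and not eclipse the C8 branch and its C–O dipole, the cyclic counterpart of the Felkin–Anh and 1,3-anti preferences of this anti-configured α-branched β-silyloxy aldehyde, which gives 6R with the C6 oxygen syn to the C11 arm. The step needs chemoselectivity for the aldehyde over the two esters and the enoate and configurational stability at C7, and the low basicity and low nucleophilicity of the organochromium reagent should secure both.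

Step 14
Reactants: 20 the ten-membered hydroxy ester
Product: 21 methyl (3aS,4R,6E,10E,11aR)-4-[(tert-butyldimethylsilyl)oxy]-10-methyl-2-oxo-2,3,3a,4,5,8,9,11a-octahydrocyclodeca[b]furan-6-carboxylate
Conditions: PPTS (cat.), toluene, 50 °C
Reagents that add atoms: none
Why: Acid-catalysed lactonisation of the γ-hydroxy ester closes the five-membered lactone at O6–C12 by 5-exo-trig acyl substitution, and because C6 and C7 are already fixed the ring fusion is trans.

Step 15
Reactants: 21 the saturated lactone
Product: 25 methyl (3aS,4R,6E,10E,11aR)-4-[(tert-butyldimethylsilyl)oxy]-10-methyl-3-methylidene-2-oxo-2,3,3a,4,5,8,9,11a-octahydrocyclodeca[b]furan-6-carboxylate, via lithium enolate 22 (not isolated), via Mannich base 23 (not isolated), via trimethylammonium iodide 24 (not isolated)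
Conditions: LiN(SiMe3)2 (1.1 equiv), THF, −78 °C; CH2=NMe2+ I−, −78 → 0 °C; then MeI, MeOH, rt; then NaHCO3 (aq.), CH2Cl2, rt
Reagents that add atoms: Eschenmoser's salt (N,N-dimethylmethyleneiminium iodide) C=[N+](C)C.[I-]
Why: α-Methylenation of a γ-butyrolactone by enolate Mannich reaction with Eschenmoser's salt, N-methylation and β-elimination of trimethylamine, which relies on the lactone α-CH2 (C11) being deprotonated faster than the γ-positions of the C10 enoate at −78 °C.

Step 16
Reactants: 25 the silylated α-methylene lactone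
Product: 26 methyl (3aR,4R,6E,10E,11aR)-4-hydroxy-10-methyl-3-methylidene-2-oxo-2,3,3a,4,5,8,9,11a-octahydrocyclodeca[b]furan-6-carboxylate
Conditions: HF·pyridine, THF, 0 °C → rt
Reagents that add atoms: none
Why: Desilylation with HF·pyridine, acidic rather than basic, should free the C8 hydroxyl without conjugate addition to the α-methylene lactone, migration of the lactone acyl group to O8 or attack on the C14 ester.

Step 17
Reactants: 26 the C8 alcohol
Product: 27 methyl (3aR,4R,6E,10E,11aR)-10-methyl-3-methylidene-4-[(2-methylprop-2-enoyl)oxy]-2-oxo-2,3,3a,4,5,8,9,11a-octahydrocyclodeca[b]furan-6-carboxylate (CNP0317149.1)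
Conditions: methacrylic anhydride, Et3N, DMAP (cat.), CH2Cl2, 0 °C → rt
Reagents that add atoms: methacrylic anhydride C=C(C)C(=O)OC(=O)C(C)=C
Why: DMAP-catalysed acyl transfer esterifies the secondary C8 alcohol with retention of configuration, since no bond to C8 is broken.

**Compound list**

1 | (S)-benzyl glycidyl ether | C1O[C@@H]1COCc2ccccc2 | starting material
2 | methyl (3S)-4-(benzyloxy)-3-hydroxybutanoate | COC(=O)C[C@H](O)COCc1ccccc1 | intermediate
3 | allyl bromide | C=CCBr | starting material
4 | dilithium alkoxide enolate of 2 (deprotonated at O on C8 and at C7) | COC(O[Li])=C[C@H](O[Li])COCc1ccccc1 | intermediate (not isolated)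
5 | methyl (2R)-2-[(1S)-2-(benzyloxy)-1-hydroxyethyl]pent-4-enoate | COC(=O)[C@H](CC=C)[C@H](O)COCc1ccccc1 | intermediate
6 | (2S,3S)-4-(benzyloxy)-2-(prop-2-en-1-yl)butane-1,3-diol | OC[C@H](CC=C)[C@H](O)COCc1ccccc1 | intermediate
7 | (2S,3S)-2-allyl-4-(benzyloxy)-1,3-bis[(tert-butyldimethylsilyl)oxy]butane | CC(C)(C)[Si](C)(C)OC[C@H](CC=C)[C@H](O[Si](C)(C)C(C)(C)C)COCc1ccccc1 | intermediate
8 | methyl (3S,4S)-5-(benzyloxy)-4-[(tert-butyldimethylsilyl)oxy]-3-{[(tert-butyldimethylsilyl)oxy]methyl}pentanoate | COC(=O)C[C@@H](CO[Si](C)(C)C(C)(C)C)[C@H](O[Si](C)(C)C(C)(C)C)COCc1ccccc1 | intermediate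
9 | methyl (3S,4S)-4-[(tert-butyldimethylsilyl)oxy]-3-{[(tert-butyldimethylsilyl)oxy]methyl}-5-hydroxypentanoate | COC(=O)C[C@@H](CO[Si](C)(C)C(C)(C)C)[C@H](O[Si](C)(C)C(C)(C)C)CO | intermediate
10 | trimethyl phosphonoacetate | COC(=O)CP(=O)(OC)OC | starting material
11 | methyl (3S,4S)-4-[(tert-butyldimethylsilyl)oxy]-3-{[(tert-butyldimethylsilyl)oxy]methyl}-5-{[(trifluoromethyl)sulfonyl]oxy}pentanoate | COC(=O)C[C@@H](CO[Si](C)(C)C(C)(C)C)[C@H](O[Si](C)(C)C(C)(C)C)COS(=O)(=O)C(F)(F)F | intermediate (not isolated)
12 | dimethyl (4R,5S)-4-[(tert-butyldimethylsilyl)oxy]-5-{[(tert-butyldimethylsilyl)oxy]methyl}-2-(dimethoxyphosphoryl)heptanedioate, both C10 epimers | COC(=O)C(P(=O)(OC)OC)C[C@@H](O[Si](C)(C)C(C)(C)C)[C@@H](CC(=O)OC)CO[Si](C)(C)C(C)(C)C | intermediate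
13 | 4-pentyn-1-ol | C#CCCCO | starting material
14 | dimethyl[(1E)-5-(dimethylalumanyloxy)-2-methylpent-1-en-1-yl]alumane | C[Al](C)/C=C(C)/CCCO[Al](C)C | intermediate (not isolated)
15 | (4E)-5-iodo-4-methylpent-4-en-1-ol | I/C=C(C)/CCCO | intermediate
16 | (4E)-5-iodo-4-methylpent-4-enal | I/C=C(C)/CCC=O | intermediate
17 | dimethyl (2E,4R,5S)-4-[(tert-butyldimethylsilyl)oxy]-5-{[(tert-butyldimethylsilyl)oxy]methyl}-2-[(4E)-5-iodo-4-methylpent-4-en-1-ylidene]heptanedioate | I/C=C(C)/CC/C=C(C(=O)OC)\C[C@@H](O[Si](C)(C)C(C)(C)C)[C@@H](CC(=O)OC)CO[Si](C)(C)C(C)(C)C | intermediate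
18 | dimethyl (2E,4R,5S)-4-[(tert-butyldimethylsilyl)oxy]-5-(hydroxymethyl)-2-[(4E)-5-iodo-4-methylpent-4-en-1-ylidene]heptanedioate | I/C=C(C)/CC/C=C(C(=O)OC)\C[C@@H](O[Si](C)(C)C(C)(C)C)[C@@H](CC(=O)OC)CO | intermediate
19 | dimethyl (2E,4R,5R)-4-[(tert-butyldimethylsilyl)oxy]-5-formyl-2-[(4E)-5-iodo-4-methylpent-4-en-1-ylidene]heptanedioate | I/C=C(C)/CC/C=C(C(=O)OC)\C[C@@H](O[Si](C)(C)C(C)(C)C)[C@@H](CC(=O)OC)C=O | intermediate
20 | methyl (1E,5E,7R,8S,9R)-9-[(tert-butyldimethylsilyl)oxy]-7-hydroxy-8-(2-methoxy-2-oxoethyl)-5-methylcyclodeca-1,5-diene-1-carboxylate | CC(C)(C)[Si](C)(C)O[C@@H]1C/C(C(=O)OC)=C\CC/C(C)=C/[C@@H](O)[C@@H]1CC(=O)OC | intermediate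
21 | methyl (3aS,4R,6E,10E,11aR)-4-[(tert-butyldimethylsilyl)oxy]-10-methyl-2-oxo-2,3,3a,4,5,8,9,11a-octahydrocyclodeca[b]furan-6-carboxylate | CC(C)(C)[Si](C)(C)O[C@@H]1C/C(C(=O)OC)=C\CC/C(C)=C/[C@H]2OC(=O)C[C@@H]21 | intermediate
22 | lithium enolate of 21 (C11=C12–OLi) | CC(C)(C)[Si](C)(C)O[C@@H]1C/C(C(=O)OC)=C\CC/C(C)=C/[C@H]2OC(O[Li])=C[C@@H]21 | intermediate (not isolated)
23 | C11-(dimethylaminomethyl) derivative of 21 (Mannich base, C11 epimers) | CC(C)(C)[Si](C)(C)O[C@@H]1C/C(C(=O)OC)=C\CC/C(C)=C/[C@H]2OC(=O)C(CN(C)C)[C@@H]21 | intermediate (not isolated)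
24 | C11-(trimethylammoniomethyl) derivative of 21, iodide salt | CC(C)(C)[Si](C)(C)O[C@@H]1C/C(C(=O)OC)=C\CC/C(C)=C/[C@H]2OC(=O)C(C[N+](C)(C)C)[C@@H]21.[I-] | intermediate (not isolated)
25 | methyl (3aS,4R,6E,10E,11aR)-4-[(tert-butyldimethylsilyl)oxy]-10-methyl-3-methylidene-2-oxo-2,3,3a,4,5,8,9,11a-octahydrocyclodeca[b]furan-6-carboxylate | CC(C)(C)[Si](C)(C)O[C@@H]1C/C(C(=O)OC)=C\CC/C(C)=C/[C@H]2OC(=O)C(=C)[C@@H]21 | intermediate
26 | methyl (3aR,4R,6E,10E,11aR)-4-hydroxy-10-methyl-3-methylidene-2-oxo-2,3,3a,4,5,8,9,11a-octahydrocyclodeca[b]furan-6-carboxylate | O[C@@H]1C/C(C(=O)OC)=C\CC/C(C)=C/[C@H]2OC(=O)C(=C)[C@@H]21 | intermediate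
27 | methyl (3aR,4R,6E,10E,11aR)-10-methyl-3-methylidene-4-[(2-methylprop-2-enoyl)oxy]-2-oxo-2,3,3a,4,5,8,9,11a-octahydrocyclodeca[b]furan-6-carboxylate | C=C(C)C(=O)O[C@@H]1C/C(C(=O)OC)=C\CC/C(C)=C/[C@H]2OC(=O)C(=C)[C@@H]21 | target

**Step count**

Total: 17 steps. Longest linear sequence: 15 steps (steps 1–7 and 10–17, from 1); steps 8 and 9 make the side branch.

**Steps most likely to fail**

1. Step 13. Ring closure may lose out to intermolecular coupling and to reduction of the C–I bond because of transannular strain in the ten-membered transition state, and the facial selectivity at C6 may erode under the ring constraints. The fallback sets out from 12 and 15 and returns at 21; it makes C5–C6 between two molecules, where open-chain Felkin–Anh control applies, and closes the ring at C1=C10 instead. Phosphonate 12 would be desilylated at the primary position (HF·pyridine, pyridine, THF) to the phosphonate alcohol F1 and oxidised (Dess–Martin periodinane, pyridine) to the phosphonate aldehyde F2. Intermolecular Nozaki–Hiyama–Kishi coupling of F2 with iodo alcohol 15 (CrCl2, NiCl2 cat., DMSO) should give the diol F3, which would be lactonised (PPTS, toluene) to the hydroxy lactone F4. Oxidation of the primary alcohol (Dess–Martin periodinane) would give the lactone aldehyde F5, and an intramolecular Horner–Wadsworth–Emmons reaction (LiCl, DBU, MeCN, high dilution), which favours the ring-cis enoate in a ten-membered ring, would deliver lactone 21.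

2. Step 7. Displacement at the β-branched, β-silyloxy primary carbon may be outpaced by intramolecular capture of the triflate by the C12 ester carbonyl or the C6 silyl ether oxygen, or diverted to O-alkylation of the phosphonate anion. The fallback sets out from 9 and returns at 12; it forms C9–C10 by carbonyl condensation instead of substitution. Alcohol 9 would be oxidised (Dess–Martin periodinane, pyridine) to the α-silyloxy aldehyde F6, condensed with 10 in a Knoevenagel reaction (TiCl4, N-methylmorpholine, THF, 0 °C) to the alkylidene phosphonoacetate F7, and reduced in the conjugate sense (NaBH4, EtOH, 0 °C) to phosphonate 12.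

3. Step 15. The amide base may deprotonate the positions γ to the C10 enoate (C9, C2) or add to the enoate instead of forming the lactone enolate cleanly, leading to deconjugation and loss of material. The fallback sets out from 21 and returns at 23; it replaces the lithium enolate by a neutral silyl ketene acetal. Soft enolisation of the lactone (TMSOTf, Et3N, CH2Cl2, 0 °C), which the enoate, lacking an α-hydrogen, cannot undergo, would give the 2-silyloxyfuran-type ketene acetal F8. A Mukaiyama–Mannich reaction of F8 with Eschenmoser's salt (CH2Cl2, rt) would give Mannich base 23, which continues as in step 15 (MeI; NaHCO3) to 25.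

**Further compounds**

F1 | step 13 | dimethyl (4R,5S)-4-[(tert-butyldimethylsilyl)oxy]-2-(dimethoxyphosphoryl)-5-(hydroxymethyl)heptanedioate | COC(=O)C(P(=O)(OC)OC)C[C@@H](O[Si](C)(C)C(C)(C)C)[C@@H](CC(=O)OC)CO
F2 | step 13 | dimethyl (4R,5R)-4-[(tert-butyldimethylsilyl)oxy]-2-(dimethoxyphosphoryl)-5-formylheptanedioate | COC(=O)C(P(=O)(OC)OC)C[C@@H](O[Si](C)(C)C(C)(C)C)[C@@H](CC(=O)OC)C=O
F3 | step 13 | dimethyl (4R,5S)-4-[(tert-butyldimethylsilyl)oxy]-2-(dimethoxyphosphoryl)-5-[(1R,2E)-1,6-dihydroxy-3-methylhex-2-en-1-yl]heptanedioate | OCCC/C(C)=C/[C@@H](O)[C@H](CC(=O)OC)[C@H](O[Si](C)(C)C(C)(C)C)CC(P(=O)(OC)OC)C(=O)OC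
F4 | step 13 | methyl (4R)-4-[(tert-butyldimethylsilyl)oxy]-2-(dimethoxyphosphoryl)-4-{(2R,3S)-2-[(1E)-5-hydroxy-2-methylpent-1-en-1-yl]-5-oxotetrahydrofuran-3-yl}butanoate | OCCC/C(C)=C/[C@H]1OC(=O)C[C@@H]1[C@H](O[Si](C)(C)C(C)(C)C)CC(P(=O)(OC)OC)C(=O)OC
F5 | step 13 | methyl (4R)-4-[(tert-butyldimethylsilyl)oxy]-2-(dimethoxyphosphoryl)-4-{(2R,3S)-2-[(1E)-2-methyl-5-oxopent-1-en-1-yl]-5-oxotetrahydrofuran-3-yl}butanoate | O=CCC/C(C)=C/[C@H]1OC(=O)C[C@@H]1[C@H](O[Si](C)(C)C(C)(C)C)CC(P(=O)(OC)OC)C(=O)OC
F6 | step 7 | methyl (3S,4S)-4-[(tert-butyldimethylsilyl)oxy]-3-{[(tert-butyldimethylsilyl)oxy]methyl}-5-oxopentanoate | COC(=O)C[C@@H](CO[Si](C)(C)C(C)(C)C)[C@H](O[Si](C)(C)C(C)(C)C)C=O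
F7 | step 7 | dimethyl (4S,5S)-4-[(tert-butyldimethylsilyl)oxy]-5-{[(tert-butyldimethylsilyl)oxy]methyl}-2-(dimethoxyphosphoryl)hept-2-enedioate (either alkene geometry) | COC(=O)C[C@@H](CO[Si](C)(C)C(C)(C)C)[C@H](O[Si](C)(C)C(C)(C)C)C=C(C(=O)OC)P(=O)(OC)OC
F8 | step 15 | methyl (3aS,4R,6E,10E,11aR)-4-[(tert-butyldimethylsilyl)oxy]-10-methyl-2-[(trimethylsilyl)oxy]-3a,4,5,8,9,11a-hexahydrocyclodeca[b]furan-6-carboxylate | CC(C)(C)[Si](C)(C)O[C@@H]1C/C(C(=O)OC)=C\CC/C(C)=C/[C@H]2OC(O[Si](C)(C)C)=C[C@@H]21
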